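## Structural features

The target is a single oxane ring (O1, C2 to C6) with three carbon substituents: a 4-hydroxyphenyl group on C2, an (E)-3-(4-hydroxyphenyl)prop-2-enyl arm on C3 and a hydroxy(4-hydroxyphenyl)methyl arm on C5; C4 and C6 are plain methylenes. C2 (R) and C3 (S) are adjacent and cis, C5 (R) is cis to both, and the fourth stereocentre, the exocyclic carbinol (R), stands next to C5. Because all three ring substituents are cis, no chair can place them all equatorial, so the array is not the thermodynamic one. Epimerisation at C2 (ionisation of the benzylic C2–O1 bond) or at C5 (whenever C5 is α to a carbonyl group) would run downhill and must be prevented by kinetic control. The fragile groups are the two 4-hydroxybenzylic C–O bonds (C2–O1 and the carbinol), which ionise towards quinone methides under acid, the electron-rich styrene and the three phenols. The real difficulty is to set the cis C2/C3 pair in the absolute sense and then to place C5 and the carbinol, neither of which has a strongly directing neighbour. The key step exploits that O1–C2 is the carbonyl group of a 4-oxygenated benzaldehyde and that C3–C4–C5–C6 is a four-carbon diene unit, with C6 entering as a removable methoxy-bearing acetal carbon.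

## Logic of the disconnections

29 ⇒ 28. The cuts are two aryl O–Si bonds and one aryl O–acyl bond. The phenols are masked because they would interfere with the organometallic, oxidation and Lewis-acid steps. The demand is one mild, basic operation that frees all three phenols without ever exposing the 4-hydroxybenzylic C–O bonds to acid.

28 ⇒ 27 ⇒ 26 ⇒ 23 + 25 (from 24). The cuts are the carbinol C–H bond and then the carbinol C–aryl bond. This shrinks the C5 arm to a one-carbon aldehyde, the same carbon that the diene carries as CH2O. The α-carbon C5 has two nearly equal CH2 neighbours, so the addition of 25 to 23 cannot be trusted for face selectivity; the epimers 26 are therefore merged in ketone 27 and the centre is set by a chiral reducing agent. The demand is reagent control in 27 ⇒ 28 and non-equilibrating handling of 23 and 27 at C5.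

23 ⇒ 22 ⇒ 21 ⇒ 18 + 20. The cut is the styrene C=C bond. It returns the C3 arm to a two-carbon aldehyde, that is to the oxyethyl chain of the diene, and it brings the third aryl ring in as 20 (from 19). Working on this arm first means the carbinol is made last and never needs protection. The demand is an E-selective olefination of an enolisable aldehyde beside an aryl ester.

18 ⇒ 17 ⇒ 16. These are changes of oxidation level and protection at the C3 arm only. The demand is that the benzyl ether of 16 is cleaved by hydrogenolysis before any styrene exists and without touching the ring C2–O1 bond.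

16 ⇒ 15 ⇒ 14. A C6–H bond is exchanged for C6–OMe and the C4–H/C5–H pair for the C4=C5 alkene. This converts the saturated oxane into a 6-alkoxy-3,6-dihydro-2H-pyran, the retron of an oxa-Diels–Alder reaction. The demands are that hydrogen adds to the face of 14 opposite its three cis substituents, and that the acetal of 15 ionises at C6 without ionising C2–O1.

14 ⇒ 11 + 13. The cuts are C2–C3 and O1–C6. One step gives the ring, two skeletal bonds and the cis C2/C3 pair from two fragments of similar size. The demand falls on the diene: in 11 the methoxy group must be trans to C3 and the C3=C4 alkene must be E, so that both terminal substituents point outward; the catalyst must choose the aldehyde face of 13 (made from 12).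

11 ⇒ 10. The cut is the enol-ether C–O bond. An alkenyl iodide of defined geometry is a safer carrier of the C1=C2 geometry than any enol-ether-forming olefination. The demand is a stereoretentive C–O coupling.

10 ⇒ 9 ⇒ 4 + 5. The cuts are the C2–C3 bond between the two alkenes and the C–I bond. An anti-carbometalation of 5 by 7 (via 8) holds the metal, and hence iodine and later methoxy, cis to the CH2O group by chelation. The demand is that 7 is formed and transferred with retention of its E geometry.

4 ⇒ 2 ⇒ 1. The cuts are C–I/C–H across the alkyne and the benzyl ether. The demand is a syn hydrometalation with the metal on the terminal carbon. The commercial starting materials are 1, 5, 12, 19 and 24.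

## Other disconnections considered

Alternative 1: The cut is at C2–C3 and at the C5–carbinol bond, both aldol bonds from one aldehyde A3 to the two α-carbons of the five-carbon bis-imide A1. In the forward key step both ends of A1 are soft-enolised (magnesium halide, amine base, silyl chloride) and add to two molecules of A3 to give the bis-anti-aldol adduct A2; no ring closes. In its favour: the C2/C3 pair and the C5/carbinol pair of the target are both anti-aldol relationships of the same absolute sense, so A2 is twofold-symmetric and carries all four stereocentres of the target from one auxiliary antipode. Aromatic aldehydes are the best substrates for this type of anti-aldol, and no stereocentre is made and then erased. Against it here: the two ends of A2 must diverge, one acyl carbon becoming C6 (closed by the remote carbinol oxygen) and the other the first CH2 of the C3 arm, which needs a one-carbon homologation before the styrene can be made. The ring closure requires activating primary hydroxyls next to electron-rich benzylic carbinols that ionise or retro-aldolise easily, and the second carbinol could bridge onto the cis C3 arm. Double soft enolisation of a 1,5-bis-imide and the low electrophilicity of A3 are open points. Comparison: on structure it is the better plan in stereo-economy (four centres in one step against three, one, one in the chosen plan, with a sacrificial C6 centre there) and probably the shorter, perhaps ten steps. On mechanism it relies on a stoichiometric auxiliary, where the chosen plan takes its chirality from a catalyst and forms the ring and the C2–O1 bond in the same event without manipulating a benzylic C–O bond. On convergence the two are equal.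

Alternative 2: The cut is at C5–C6, after reconnecting the carbinol carbon with the far end of the C3 arm into a cyclohexene. In the forward key step a silyl triflate ionises the methoxymethyl ether A4; the resulting O=CH2 carbon adds to the styrenyl alkene and the oxane closes as the bridged bicycle A5, with proton loss away from the bridgehead. In its favour: the C3 and C5 arms are the two ends of one three-carbon bridge, so their cis relationship is enforced by construction and not by a facial hydrogenation. Ozonolysis of A5 would unveil exactly an aryl ketone on C5 and an acetaldehyde arm on C3, the same functional groups the chosen plan reaches. No C6 stereocentre has to be erased, and the bridgehead rule fixes the regiochemistry of proton loss. Against it here: the key step creates no absolute stereochemistry; A4 already contains two stereocentres that need their own asymmetric synthesis, one of them a carbinol next to a ring CH with two CH2 neighbours. The ionising conditions meet an electron-rich benzylic ether whose ionisation would scramble C2, the benzylic cation intermediate has other exits, and the carbinol still has to be set by reduction after the ring is cleaved. Comparison: on structure it is better for the C3/C5 relationship and equal in needing a late reagent-controlled ketone reduction. On mechanism it is weaker, because a cationic step runs beside a donor-substituted benzylic ether where the chosen plan uses a neutral pericyclic step. On step economy the two are probably equal.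

Alternative 3: The cut is at O1–C6, with the ring carbons C3 to C6 drawn from a furan. In the forward key step a positive-bromine oxidant in wet ether solvent opens the furan of the (S)-carbinol A6, and the carbinol oxygen closes onto the unmasked C6 aldehyde to give the hemiacetal pyranone A7. In its favour: A6 is an aromatic, easily made compound with a single stereocentre that well-established asymmetric ketone reductions can set. The ring oxygen, a reducible C6 hemiacetal and a C5 carboxyl group at the right oxidation level for the aryl ketone all arrive in one step. Against it here: only C2 is defined. The C3 arm must be built on a ketone carbon and then deoxygenated cis to the aryl group, and C5 must be set by reducing a doubly activated alkene, so two centres are left to substrate control. The C2–H of A7 is flanked by a ketone, an aryl group and the ring oxygen and is prone to racemisation; the oxidant can also brominate the electron-rich aryl ring, and the ester slows the furan oxidation. Comparison: on structure it is equal to the chosen plan in erasing C6 by ionic reduction and in hydrogenating C4=C5, and better in the simplicity of its early steps. On mechanism it is worse, because C2/C3 and C5 are not fixed by the key step and C2 is labile. On step economy it is likely longer after the key step.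

Key step: step 7

## Remarks on the chemistry (corrections and assumptions)

- **Diene descriptor.** The diene that the cycloaddition needs has its methoxy group trans to C3; by the sequence rules this is (1Z,3E), because CH2OSi outranks the vinyl carbon on C2. "E,E" would denote the isomer with the methoxy group turned inward, which cannot easily reach a reactive s-cis form.
- **Diene assembly.** A 2-halo-3-methoxyallyl ether made by halogenation and dehydrohalogenation of a 3-methoxyacrylate and reduction would carry halogen and methoxy on the same side. A stereoretentive cross-coupling would then place the chain cis to methoxy, the wrong isomer. The diene is therefore built by chelation-controlled carbometalation (steps 3 to 5).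
- **Protecting groups.** The C3 arm carries a benzyl ether in place of a 4-methoxybenzyl ether, which would not be safe under the hydrogenation and BF3/silane steps. The aldehyde carries a pivalate in place of a silyl ether: it makes the aldehyde a better heterodienophile and protects the C2–O1 benzylic bond against ionisation in step 9. The C5 arm keeps its tert-butyldimethylsilyl ether.
- **Assumption on the catalyst antipode.** The catalyst built from (1R,2S)-1-aminoindan-2-ol is taken to direct the diene to the Re face of the aldehyde, as it does with α-oxygenated aliphatic aldehydes; should the sense prove opposite, the (1S,2R) antipode is used with no other change.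
- **Convention.** Salts formed by simple deprotonation of a numbered compound in the same flask are treated as forms of that compound. Changes of the C3 and C5 descriptors along the route reflect changes in substituent priority, not in configuration.

## Route

Step 1
Reactants: 1 but-3-yn-1-ol
Product: 2 benzyl but-3-yn-1-yl ether
Conditions: NaH, BnBr, Bu4NI (cat.), THF, 0 °C → rt
Reagents that add atoms: benzyl bromide, BrCc1ccccc1
Why: Williamson etherification of the sodium alkoxide. The benzyl ether tolerates organolithium reagents, Lewis acid and the platinum hydrogenation, and it can be removed by hydrogenolysis before any styrene is present.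

Step 2
Reactants: 2 benzyl but-3-yn-1-yl ether
Product: 4 (E)-4-(benzyloxy)-1-iodobut-1-ene, via (E)-alkenylzirconocene chloride 3 (not isolated)
Conditions: Cp2Zr(H)Cl, THF, rt; then I2, 0 °C
Reagents that add atoms: iodine, II
Why: Hydrozirconation adds Zr–H syn across the terminal alkyne with zirconium on the terminal carbon, and iodinolysis of the C–Zr bond proceeds with retention. This fixes the E geometry of the future C3=C4 bond of the diene.

Step 3
Reactants: 4 (E)-4-(benzyloxy)-1-iodobut-1-ene; 5 prop-2-yn-1-ol
Product: 9 (2Z,3E)-6-(benzyloxy)-2-(iodomethylidene)hex-3-en-1-ol, via (E)-4-(benzyloxy)but-1-enyllithium 6 (not isolated), via (E)-4-(benzyloxy)but-1-enylmagnesium bromide 7 (not isolated), via cyclic alkenylmagnesium alkoxide 8 (not isolated)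
Conditions: 4, t-BuLi (2 equiv), Et2O, −78 °C; MgBr2·OEt2, −78 → 0 °C; add to 5 pretreated with EtMgBr (1 equiv, THF, 0 °C); CuI (10 mol %), rt → 40 °C; then I2, THF, −30 → 0 °C
Reagents that add atoms: iodine, II
Why: Copper-catalysed anti-carbomagnesiation of a propargylic alkoxide: the alkenyl group adds to the internal alkyne carbon while magnesium is held on the terminal carbon in a five-membered chelate with the alkoxide oxygen. Iodinolysis with retention therefore places iodine cis to CH2OH and trans to the alkenyl chain. Iodine–lithium exchange and transmetalation to magnesium both keep the E alkene.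

Step 4
Reactants: 9 (2Z,3E)-6-(benzyloxy)-2-(iodomethylidene)hex-3-en-1-ol
Product: 10 (1Z,3E)-6-(benzyloxy)-2-{[(tert-butyldimethylsilyl)oxy]methyl}-1-iodohexa-1,3-diene
Conditions: TBSCl, imidazole, CH2Cl2, 0 °C → rt
Reagents that add atoms: tert-butyldimethylsilyl chloride, C[Si](C)(Cl)C(C)(C)C
Why: Standard silylation of a primary allylic alcohol. This silyl ether is chosen for the C5 arm because mild acid can later remove it in the presence of aryl silyl ethers.

Step 5
Reactants: 10 (1Z,3E)-6-(benzyloxy)-2-{[(tert-butyldimethylsilyl)oxy]methyl}-1-iodohexa-1,3-diene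
Product: 11 (1Z,3E)-6-(benzyloxy)-2-{[(tert-butyldimethylsilyl)oxy]methyl}-1-methoxyhexa-1,3-diene
Conditions: CuI (10 mol %), 3,4,7,8-tetramethyl-1,10-phenanthroline (20 mol %), Cs2CO3, MeOH (5 equiv), toluene, 80 °C, sealed vessel
Reagents that add atoms: methanol, CO
Why: Ullmann-type copper-catalysed C–O coupling of an alkenyl iodide with an aliphatic alcohol, a stereoretentive process. The methoxy group inherits the position cis to CH2OSi and trans to C3; the enol ether is purified on base-washed silica.

Step 6
Reactants: 12 4-hydroxybenzaldehyde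
Product: 13 4-formylphenyl pivalate
Conditions: PivCl, Et3N, DMAP (cat.), CH2Cl2, 0 °C → rt
Reagents that add atoms: pivaloyl chloride, CC(C)(C)C(Cl)=O
Why: Acylation of the phenol. The acyloxy group makes the aldehyde more electrophilic than a silyloxy group would and later holds back ionisation of the C2–O1 benzylic bond.

Step 7
Reactants: 11 (1Z,3E)-6-(benzyloxy)-2-{[(tert-butyldimethylsilyl)oxy]methyl}-1-methoxyhexa-1,3-diene; 13 4-formylphenyl pivalate
Product: 14 4-[(2R,3S,6S)-3-[2-(benzyloxy)ethyl]-5-{[(tert-butyldimethylsilyl)oxy]methyl}-6-methoxy-3,6-dihydro-2H-pyran-2-yl]phenyl pivalate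
Conditions: [CrCl(C27H29NO2)] (5 mol %; chloride of trivalent chromium with the doubly deprotonated Schiff base of 3-(1-adamantyl)-5-methylsalicylaldehyde and (1R,2S)-1-aminoindan-2-ol), 4 Å molecular sieves, minimal tert-butyl methyl ether, rt, 24–48 h
Reagents that add atoms: none
Why: The chromium centre binds the aldehyde oxygen of 13 as a Lewis acid, and diene 11 adds through a concerted but asynchronous [4+2] transition state in which the C2–C3 bond (diene C4 to the carbonyl carbon) forms ahead of the O1–C6 bond. The closest known reaction type is the hetero-Diels–Alder reaction of 1-methoxybuta-1,3-diene with aldehydes under tridentate Schiff-base chromium chloride catalysts; this 2,4-disubstituted diene is a new substrate of that class. The dihydropyran ring closes in the cycloaddition itself, as a suprafacial [4+2] closure with both new bonds on one face of the s-cis diene. C2 is set by the catalyst, which shields one face of the bound aldehyde so that the diene should add to the Re face (2R). C3 follows from the endo topology together with the E geometry of the C3=C4 alkene: the aryl group lies under the diene and ends cis to the outward C3 arm. C6 follows from the outward methoxy group of the (1Z) enol ether and also ends cis; this centre is removed in step 9. The step needs regio-, endo- and face selectivity: the methoxy group polarises the diene so that only its C4 terminus attacks carbon, the outward position of both terminal substituents lets the diene reach the s-cis form, and the pivalate raises the electrophilicity of the aldehyde.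

Step 8
Reactants: 14 4-[(2R,3S,6S)-3-[2-(benzyloxy)ethyl]-5-{[(tert-butyldimethylsilyl)oxy]methyl}-6-methoxy-3,6-dihydro-2H-pyran-2-yl]phenyl pivalate
Product: 15 4-[(2R,3R,5S,6S)-3-[2-(benzyloxy)ethyl]-5-{[(tert-butyldimethylsilyl)oxy]methyl}-6-methoxyoxan-2-yl]phenyl pivalate
Conditions: H2 (1 atm), PtO2 (5 mol %), EtOAc, rt
Reagents that add atoms: none
Why: Heterogeneous syn hydrogenation of the trisubstituted alkene from the face opposite the aryl group, the C3 arm and the C6 methoxy group, which all stand on one face. The new C5–H bond therefore lies anti to them and CH2OSi ends cis to the other three substituents. Platinum is preferred to palladium to avoid allylic hydrogenolysis, double-bond migration towards C3 and loss of the benzyl ether.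

Step 9
Reactants: 15 4-[(2R,3R,5S,6S)-3-[2-(benzyloxy)ethyl]-5-{[(tert-butyldimethylsilyl)oxy]methyl}-6-methoxyoxan-2-yl]phenyl pivalate
Product: 16 4-[(2R,3R,5R)-3-[2-(benzyloxy)ethyl]-5-{[(tert-butyldimethylsilyl)oxy]methyl}oxan-2-yl]phenyl pivalate
Conditions: Et3SiH, BF3·OEt2, CH2Cl2, −78 → −40 °C
Reagents that add atoms: none
Why: Ionic reduction of a cyclic acetal: BF3 removes methoxide to give the O1=C6 oxocarbenium ion and the silane delivers hydride, so C6 becomes a methylene and no stereocentre is formed. The acyloxy-substituted aryl ring disfavours the competing ionisation of C2–O1. Low temperature and excess silane limit proton loss from C5 and loss of the silyl ether.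

Step 10
Reactants: 16 4-[(2R,3R,5R)-3-[2-(benzyloxy)ethyl]-5-{[(tert-butyldimethylsilyl)oxy]methyl}oxan-2-yl]phenyl pivalate
Product: 17 4-[(2R,3R,5R)-5-{[(tert-butyldimethylsilyl)oxy]methyl}-3-(2-hydroxyethyl)oxan-2-yl]phenyl pivalate
Conditions: H2 (1 atm), Pd/C (10 %), EtOAc, rt
Reagents that add atoms: none
Why: Hydrogenolysis of the primary benzyl ether. No alkene is present at this stage, and the ring C2–O1 bond (secondary, cyclic, on an electron-poor ring) should be cleaved much more slowly.

Step 11
Reactants: 17 4-[(2R,3R,5R)-5-{[(tert-butyldimethylsilyl)oxy]methyl}-3-(2-hydroxyethyl)oxan-2-yl]phenyl pivalate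
Product: 18 4-[(2R,3R,5R)-5-{[(tert-butyldimethylsilyl)oxy]methyl}-3-(2-oxoethyl)oxan-2-yl]phenyl pivalate
Conditions: triacetoxyperiodinane [1,1,1-triacetoxy-1,2-benziodoxol-3(1H)-one], NaHCO3, CH2Cl2, 0 °C → rt
Reagents that add atoms: none
Why: Buffered periodinane oxidation of a primary alcohol. C3 is β to the new carbonyl group, so no stereocentre is at risk.

Step 12
Reactants: 19 diethyl (4-hydroxybenzyl)phosphonate
Product: 20 diethyl {4-[(tert-butyldimethylsilyl)oxy]benzyl}phosphonate
Conditions: TBSCl, imidazole, DMF, rt
Reagents that add atoms: tert-butyldimethylsilyl chloride, C[Si](C)(Cl)C(C)(C)C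
Why: Silylation of the phenol, so that the phosphonate can afterwards be deprotonated at the benzylic carbon.

Step 13
Reactants: 18 4-[(2R,3R,5R)-5-{[(tert-butyldimethylsilyl)oxy]methyl}-3-(2-oxoethyl)oxan-2-yl]phenyl pivalate; 20 diethyl {4-[(tert-butyldimethylsilyl)oxy]benzyl}phosphonate
Product: 21 4-[(2R,3S,5R)-5-{[(tert-butyldimethylsilyl)oxy]methyl}-3-[(E)-3-{4-[(tert-butyldimethylsilyl)oxy]phenyl}prop-2-en-1-yl]oxan-2-yl]phenyl pivalate
Conditions: 20, NaN(SiMe3)2, THF, 0 °C; then 18, 0 °C → rt
Reagents that add atoms: none
Why: Horner–Wadsworth–Emmons olefination with a semi-stabilised benzylic phosphonate anion. Reversible addition and elimination through the less hindered trans oxaphosphetane should give the E styrene. The hindered pivalate and the silyl ethers should tolerate the amide base.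

Step 14
Reactants: 21 4-[(2R,3S,5R)-5-{[(tert-butyldimethylsilyl)oxy]methyl}-3-[(E)-3-{4-[(tert-butyldimethylsilyl)oxy]phenyl}prop-2-en-1-yl]oxan-2-yl]phenyl pivalate
Product: 22 4-[(2R,3S,5S)-3-[(E)-3-{4-[(tert-butyldimethylsilyl)oxy]phenyl}prop-2-en-1-yl]-5-(hydroxymethyl)oxan-2-yl]phenyl pivalate
Conditions: camphorsulfonic acid (0.1 equiv), MeOH/CH2Cl2, 0 °C
Reagents that add atoms: none
Why: Acid-catalysed methanolysis removes a primary alkyl silyl ether much faster than an aryl silyl ether. The C2 aryl ring still carries the pivalate, so the ring benzylic ether is not ionised.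

Step 15
Reactants: 22 4-[(2R,3S,5S)-3-[(E)-3-{4-[(tert-butyldimethylsilyl)oxy]phenyl}prop-2-en-1-yl]-5-(hydroxymethyl)oxan-2-yl]phenyl pivalate
Product: 23 4-[(2R,3S,5R)-3-[(E)-3-{4-[(tert-butyldimethylsilyl)oxy]phenyl}prop-2-en-1-yl]-5-formyloxan-2-yl]phenyl pivalate
Conditions: triacetoxyperiodinane, NaHCO3, CH2Cl2, 0 °C
Reagents that add atoms: none
Why: Buffered periodinane oxidation, neutral enough that the α-stereocentre C5 (not in its thermodynamic arrangement) should not equilibrate. The aldehyde is used at once.

Step 16
Reactants: 23 4-[(2R,3S,5R)-3-[(E)-3-{4-[(tert-butyldimethylsilyl)oxy]phenyl}prop-2-en-1-yl]-5-formyloxan-2-yl]phenyl pivalate; 24 (4-bromophenoxy)(tert-butyl)dimethylsilane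
Product: 26 4-[(2R,3S,5R)-3-[(E)-3-{4-[(tert-butyldimethylsilyl)oxy]phenyl}prop-2-en-1-yl]-5-(hydroxy{4-[(tert-butyldimethylsilyl)oxy]phenyl}methyl)oxan-2-yl]phenyl pivalate (both carbinol epimers), via 4-(tert-butyldimethylsilyloxy)phenylmagnesium bromide 25 (not isolated)
Conditions: 24, Mg, THF, rt; then 23, THF, −78 °C; aq. NH4Cl
Reagents that add atoms: none
Why: Grignard addition to the aldehyde at −78 °C, which should be much faster than attack on the hindered aryl pivalate. Face selectivity is not relied on, because the carbinol centre is set in step 18.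

Step 17
Reactants: 26 4-[(2R,3S,5R)-3-[(E)-3-{4-[(tert-butyldimethylsilyl)oxy]phenyl}prop-2-en-1-yl]-5-(hydroxy{4-[(tert-butyldimethylsilyl)oxy]phenyl}methyl)oxan-2-yl]phenyl pivalate
Product: 27 4-[(2R,3S,5R)-5-{4-[(tert-butyldimethylsilyl)oxy]benzoyl}-3-[(E)-3-{4-[(tert-butyldimethylsilyl)oxy]phenyl}prop-2-en-1-yl]oxan-2-yl]phenyl pivalate
Conditions: triacetoxyperiodinane, NaHCO3, CH2Cl2, 0 °C
Reagents that add atoms: none
Why: Periodinane oxidation of the benzylic alcohol merges both carbinol epimers into one ketone under buffered, non-equilibrating conditions.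

Step 18
Reactants: 27 4-[(2R,3S,5R)-5-{4-[(tert-butyldimethylsilyl)oxy]benzoyl}-3-[(E)-3-{4-[(tert-butyldimethylsilyl)oxy]phenyl}prop-2-en-1-yl]oxan-2-yl]phenyl pivalate
Product: 28 4-[(2R,3S,5R)-5-[(R)-hydroxy{4-[(tert-butyldimethylsilyl)oxy]phenyl}methyl]-3-[(E)-3-{4-[(tert-butyldimethylsilyl)oxy]phenyl}prop-2-en-1-yl]oxan-2-yl]phenyl pivalate
Conditions: 2-methyl-CBS-oxazaborolidine (20 mol %; the antipode that gives the (R) carbinol), catecholborane (2 equiv), toluene, −78 °C
Reagents that add atoms: none
Why: CBS reduction: the oxazaborolidine binds the ketone oxygen anti to the aryl group and delivers hydride to one face, so the appropriate catalyst enantiomer should give the (R) carbinol from an aryl alkyl ketone. Catecholborane at −78 °C does not hydroborate the styrene.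

Step 19
Reactants: 28 4-[(2R,3S,5R)-5-[(R)-hydroxy{4-[(tert-butyldimethylsilyl)oxy]phenyl}methyl]-3-[(E)-3-{4-[(tert-butyldimethylsilyl)oxy]phenyl}prop-2-en-1-yl]oxan-2-yl]phenyl pivalate
Product: 29 4-[(2R,3S,5R)-5-[(R)-hydroxy(4-hydroxyphenyl)methyl]-3-[(E)-3-(4-hydroxyphenyl)prop-2-en-1-yl]oxan-2-yl]phenol (CNP0182155.1)
Conditions: K2CO3, MeOH, rt; then aq. NH4Cl (near neutral)
Reagents that add atoms: none
Why: Carbonate in methanol cleaves the aryl pivalate by transesterification and both aryl silyl ethers by methanolysis without touching the carbinol or the oxane. The work-up stays near neutral because acid would ionise the 4-hydroxybenzylic C–O bonds.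

## Compound list

1 | but-3-yn-1-ol | C#CCCO | starting material
2 | benzyl but-3-yn-1-yl ether | C#CCCOCc1ccccc1 | intermediate
3 | chlorido[(E)-4-(benzyloxy)but-1-en-1-yl]bis(cyclopentadienyl)zirconium | Cl[Zr](/C=C/CCOCc1ccccc1)(C1C=CC=C1)C1C=CC=C1 | intermediate (not isolated)
4 | (E)-4-(benzyloxy)-1-iodobut-1-ene | I/C=C/CCOCc1ccccc1 | intermediate
5 | prop-2-yn-1-ol | C#CCO | starting material
6 | (E)-4-(benzyloxy)but-1-en-1-yllithium | [Li]/C=C/CCOCc1ccccc1 | intermediate (not isolated)
7 | (E)-4-(benzyloxy)but-1-en-1-ylmagnesium bromide | Br[Mg]/C=C/CCOCc1ccccc1 | intermediate (not isolated)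
8 | 4-[(E)-4-(benzyloxy)but-1-en-1-yl]-2,5-dihydro-1,2-oxamagnesole (cyclic alkenylmagnesium alkoxide) | [Mg]1OCC(/C=C/CCOCc2ccccc2)=C1 | intermediate (not isolated)
9 | (2Z,3E)-6-(benzyloxy)-2-(iodomethylidene)hex-3-en-1-ol | I/C=C(CO)/C=C/CCOCc1ccccc1 | intermediate
10 | (1Z,3E)-6-(benzyloxy)-2-{[(tert-butyldimethylsilyl)oxy]methyl}-1-iodohexa-1,3-diene | I/C=C(CO[Si](C)(C)C(C)(C)C)/C=C/CCOCc1ccccc1 | intermediate
11 | (1Z,3E)-6-(benzyloxy)-2-{[(tert-butyldimethylsilyl)oxy]methyl}-1-methoxyhexa-1,3-diene | CO/C=C(CO[Si](C)(C)C(C)(C)C)/C=C/CCOCc1ccccc1 | intermediate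
12 | 4-hydroxybenzaldehyde | O=Cc1ccc(O)cc1 | starting material
13 | 4-formylphenyl pivalate | O=Cc1ccc(OC(=O)C(C)(C)C)cc1 | intermediate
14 | 4-[(2R,3S,6S)-3-[2-(benzyloxy)ethyl]-5-{[(tert-butyldimethylsilyl)oxy]methyl}-6-methoxy-3,6-dihydro-2H-pyran-2-yl]phenyl pivalate | CO[C@H]1O[C@@H](c2ccc(OC(=O)C(C)(C)C)cc2)[C@@H](CCOCc2ccccc2)C=C1CO[Si](C)(C)C(C)(C)C | intermediate
15 | 4-[(2R,3R,5S,6S)-3-[2-(benzyloxy)ethyl]-5-{[(tert-butyldimethylsilyl)oxy]methyl}-6-methoxyoxan-2-yl]phenyl pivalate | CO[C@H]1O[C@@H](c2ccc(OC(=O)C(C)(C)C)cc2)[C@@H](CCOCc2ccccc2)C[C@H]1CO[Si](C)(C)C(C)(C)C | intermediate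
16 | 4-[(2R,3R,5R)-3-[2-(benzyloxy)ethyl]-5-{[(tert-butyldimethylsilyl)oxy]methyl}oxan-2-yl]phenyl pivalate | c1ccccc1COCC[C@H]2C[C@@H](CO[Si](C)(C)C(C)(C)C)CO[C@H]2c2ccc(OC(=O)C(C)(C)C)cc2 | intermediate
17 | 4-[(2R,3R,5R)-5-{[(tert-butyldimethylsilyl)oxy]methyl}-3-(2-hydroxyethyl)oxan-2-yl]phenyl pivalate | OCC[C@H]2C[C@@H](CO[Si](C)(C)C(C)(C)C)CO[C@H]2c2ccc(OC(=O)C(C)(C)C)cc2 | intermediate
18 | 4-[(2R,3R,5R)-5-{[(tert-butyldimethylsilyl)oxy]methyl}-3-(2-oxoethyl)oxan-2-yl]phenyl pivalate | O=CC[C@H]2C[C@@H](CO[Si](C)(C)C(C)(C)C)CO[C@H]2c2ccc(OC(=O)C(C)(C)C)cc2 | intermediate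
19 | diethyl (4-hydroxybenzyl)phosphonate | CCOP(=O)(Cc1ccc(O)cc1)OCC | starting material
20 | diethyl {4-[(tert-butyldimethylsilyl)oxy]benzyl}phosphonate | CCOP(=O)(Cc1ccc(O[Si](C)(C)C(C)(C)C)cc1)OCC | intermediate
21 | 4-[(2R,3S,5R)-5-{[(tert-butyldimethylsilyl)oxy]methyl}-3-[(E)-3-{4-[(tert-butyldimethylsilyl)oxy]phenyl}prop-2-en-1-yl]oxan-2-yl]phenyl pivalate | CC(C)(C)[Si](C)(C)Oc1ccc(/C=C/C[C@H]2C[C@@H](CO[Si](C)(C)C(C)(C)C)CO[C@H]2c2ccc(OC(=O)C(C)(C)C)cc2)cc1 | intermediate
22 | 4-[(2R,3S,5S)-3-[(E)-3-{4-[(tert-butyldimethylsilyl)oxy]phenyl}prop-2-en-1-yl]-5-(hydroxymethyl)oxan-2-yl]phenyl pivalate | CC(C)(C)[Si](C)(C)Oc1ccc(/C=C/C[C@H]2C[C@@H](CO)CO[C@H]2c2ccc(OC(=O)C(C)(C)C)cc2)cc1 | intermediate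
23 | 4-[(2R,3S,5R)-3-[(E)-3-{4-[(tert-butyldimethylsilyl)oxy]phenyl}prop-2-en-1-yl]-5-formyloxan-2-yl]phenyl pivalate | CC(C)(C)[Si](C)(C)Oc1ccc(/C=C/C[C@H]2C[C@@H](C=O)CO[C@H]2c2ccc(OC(=O)C(C)(C)C)cc2)cc1 | intermediate
24 | (4-bromophenoxy)(tert-butyl)dimethylsilane | Brc1ccc(O[Si](C)(C)C(C)(C)C)cc1 | starting material
25 | 4-[(tert-butyldimethylsilyl)oxy]phenylmagnesium bromide | Br[Mg]c1ccc(O[Si](C)(C)C(C)(C)C)cc1 | intermediate (not isolated)
26 | 4-[(2R,3S,5R)-3-[(E)-3-{4-[(tert-butyldimethylsilyl)oxy]phenyl}prop-2-en-1-yl]-5-(hydroxy{4-[(tert-butyldimethylsilyl)oxy]phenyl}methyl)oxan-2-yl]phenyl pivalate (carbinol epimers) | CC(C)(C)[Si](C)(C)Oc1ccc(/C=C/C[C@H]2C[C@@H](C(O)c3ccc(O[Si](C)(C)C(C)(C)C)cc3)CO[C@H]2c2ccc(OC(=O)C(C)(C)C)cc2)cc1 | intermediate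
27 | 4-[(2R,3S,5R)-5-{4-[(tert-butyldimethylsilyl)oxy]benzoyl}-3-[(E)-3-{4-[(tert-butyldimethylsilyl)oxy]phenyl}prop-2-en-1-yl]oxan-2-yl]phenyl pivalate | CC(C)(C)[Si](C)(C)Oc1ccc(/C=C/C[C@H]2C[C@@H](C(=O)c3ccc(O[Si](C)(C)C(C)(C)C)cc3)CO[C@H]2c2ccc(OC(=O)C(C)(C)C)cc2)cc1 | intermediate
28 | 4-[(2R,3S,5R)-5-[(R)-hydroxy{4-[(tert-butyldimethylsilyl)oxy]phenyl}methyl]-3-[(E)-3-{4-[(tert-butyldimethylsilyl)oxy]phenyl}prop-2-en-1-yl]oxan-2-yl]phenyl pivalate | CC(C)(C)[Si](C)(C)Oc1ccc(/C=C/C[C@H]2C[C@@H]([C@@H](O)c3ccc(O[Si](C)(C)C(C)(C)C)cc3)CO[C@H]2c2ccc(OC(=O)C(C)(C)C)cc2)cc1 | intermediate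
29 | 4-[(2R,3S,5R)-5-[(R)-hydroxy(4-hydroxyphenyl)methyl]-3-[(E)-3-(4-hydroxyphenyl)prop-2-en-1-yl]oxan-2-yl]phenol | Oc1ccc(/C=C/C[C@H]2C[C@@H]([C@@H](O)c3ccc(O)cc3)CO[C@H]2c2ccc(O)cc2)cc1 | target

## Step count and risks

Total step count: 19. Longest linear sequence: 17 steps (from 1 through steps 1 to 5, 7 to 11 and 13 to 19); steps 6 and 12 are side branches.

**Step 7 (key step).** The most likely failure is a slow cycloaddition with erosion of endo or face selectivity, because the reacting diene terminus carries a substituent, the aldehyde is aromatic, and this substitution pattern has no direct precedent under the chromium catalyst. Fallback, setting out from 11 and 13 and returning at 14: run the cycloaddition with the achiral lanthanide Lewis acid Eu(fod)3 (fod = 6,6,7,7,8,8,8-heptafluoro-2,2-dimethyloctane-3,5-dionate), a known promoter of endo-selective oxa-Diels–Alder reactions of 1-alkoxydienes with aromatic aldehydes. This gives 14 as a racemate with its mirror image, 4-[(2S,3R,6R)-3-[2-(benzyloxy)ethyl]-5-{[(tert-butyldimethylsilyl)oxy]methyl}-6-methoxy-3,6-dihydro-2H-pyran-2-yl]phenyl pivalate F1. The two are then separated by preparative chromatography on a chiral stationary phase, and 14 re-enters at step 8.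

**Step 3.** The most likely failure is incomplete carbomagnesiation, because a functionalised alkenyl Grignard reagent adds to the propargylic alkoxide more slowly than simple ones and can be lost by protonation or homocoupling. Fallback, setting out from 4 and returning at 11 (steps 3 to 5 are bypassed): 4 is converted into 6 as before and acylated with 2-[(tert-butyldimethylsilyl)oxy]-N-methoxy-N-methylacetamide to give (E)-6-(benzyloxy)-1-[(tert-butyldimethylsilyl)oxy]hex-3-en-2-one F2. Wittig methoxymethylenation of F2 with the ylide from (methoxymethyl)triphenylphosphonium chloride and KN(SiMe3)2 gives 11 together with its geometric isomer (1E,3E)-6-(benzyloxy)-2-{[(tert-butyldimethylsilyl)oxy]methyl}-1-methoxyhexa-1,3-diene F3. F3 is removed by chromatography on base-washed silica; it is in any case the isomer that cannot readily reach the reactive s-cis form.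

**Step 5.** The most likely failure is sluggish C–O coupling with competing reduction of the C–I bond or loss of the silyl ether under carbonate and methanol at 80 °C. Fallback, setting out from 10 and returning at 11: iodine–lithium exchange (t-BuLi, −78 °C) and trapping with 2-isopropoxy-4,4,5,5-tetramethyl-1,3,2-dioxaborolane give, with retention, 2-[(1Z,3E)-6-(benzyloxy)-2-{[(tert-butyldimethylsilyl)oxy]methyl}hexa-1,3-dien-1-yl]-4,4,5,5-tetramethyl-1,3,2-dioxaborolane F4. F4 is then coupled oxidatively with methanol at room temperature (Chan–Lam-type, Cu(OAc)2, Et3N, air), a known stereoretentive route from alkenyl boronates to enol ethers.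

**Step 8.** The most likely failure is insufficient face selectivity, or allylic C–O hydrogenolysis and double-bond migration on the metal surface, since the only control element is the steric bias of the ring. Fallback, setting out from 14 and returning at 15: the silyl ether is removed (Bu4NF buffered with AcOH) to give the allylic alcohol 4-[(2R,3S,6S)-3-[2-(benzyloxy)ethyl]-5-(hydroxymethyl)-6-methoxy-3,6-dihydro-2H-pyran-2-yl]phenyl pivalate F5. F5 is hydrogenated homogeneously under hydroxyl direction with Ru(OAc)2(BINAP), using the BINAP antipode that reinforces addition opposite the ring substituents (H2 under pressure, MeOH), to give 4-[(2R,3R,5S,6S)-3-[2-(benzyloxy)ethyl]-5-(hydroxymethyl)-6-methoxyoxan-2-yl]phenyl pivalate F6. Resilylation (TBSCl, imidazole) gives 15. This replaces substrate control by reagent control.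

**Step 13.** The most likely failure is enolisation and self-condensation of aldehyde 18, or attack of the phosphonate anion on the aryl pivalate, both caused by the strongly basic, weakly stabilised benzylic anion. Fallback, setting out from 18 and returning at 21: methylenation with the ylide from methyltriphenylphosphonium bromide and KN(SiMe3)2 gives 4-[(2R,3S,5R)-5-{[(tert-butyldimethylsilyl)oxy]methyl}-3-(prop-2-en-1-yl)oxan-2-yl]phenyl pivalate F7. Cross-metathesis of F7 with 4-[(tert-butyldimethylsilyl)oxy]styrene under the second-generation ruthenium benzylidene catalyst RuCl2(H2IMes)(PCy3)(=CHPh) is neutral and E-selective and gives 21.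

**Step 18.** The most likely failure is insufficient reagent control, because the alkyl side of ketone 27 is α-branched and the substrate bias may oppose the catalyst; C5 of 27 may also epimerise on handling. Fallback, setting out from 23 and returning at 28 (steps 16 and 17 are bypassed): 24 is converted (n-BuLi; ZnCl2; n-BuLi) into butyl{4-[(tert-butyldimethylsilyl)oxy]phenyl}zinc F8. F8 is added to aldehyde 23 in the presence of a catalytic chiral amino alcohol, (−)-3-exo-morpholinoisoborneol, a known catalytic enantioselective aryl transfer. The ligand antipode is chosen to direct the aryl group to the Si face of the aldehyde, which corresponds to the (R) carbinol, and the mild zinc reagent leaves the aryl pivalate alone.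

## Further compounds

F1 | step 7 | 4-[(2S,3R,6S→R)-enantiomer of 14: (2S,3R,6R)-3-[2-(benzyloxy)ethyl]-5-{[(tert-butyldimethylsilyl)oxy]methyl}-6-methoxy-3,6-dihydro-2H-pyran-2-yl]phenyl pivalate | CO[C@@H]1O[C@H](c2ccc(OC(=O)C(C)(C)C)cc2)[C@H](CCOCc2ccccc2)C=C1CO[Si](C)(C)C(C)(C)C
F2 | step 3 | (E)-6-(benzyloxy)-1-[(tert-butyldimethylsilyl)oxy]hex-3-en-2-one | CC(C)(C)[Si](C)(C)OCC(=O)/C=C/CCOCc1ccccc1
F3 | step 3 | (1E,3E)-6-(benzyloxy)-2-{[(tert-butyldimethylsilyl)oxy]methyl}-1-methoxyhexa-1,3-diene | CO/C=C(CO[Si](C)(C)C(C)(C)C)\C=C\CCOCc1ccccc1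
F4 | step 5 | 2-[(1Z,3E)-6-(benzyloxy)-2-{[(tert-butyldimethylsilyl)oxy]methyl}hexa-1,3-dien-1-yl]-4,4,5,5-tetramethyl-1,3,2-dioxaborolane | CC1(C)OB(/C=C(CO[Si](C)(C)C(C)(C)C)/C=C/CCOCc2ccccc2)OC1(C)C
F5 | step 8 | 4-[(2R,3S,6S)-3-[2-(benzyloxy)ethyl]-5-(hydroxymethyl)-6-methoxy-3,6-dihydro-2H-pyran-2-yl]phenyl pivalate | CO[C@H]1O[C@@H](c2ccc(OC(=O)C(C)(C)C)cc2)[C@@H](CCOCc2ccccc2)C=C1CO
F6 | step 8 | 4-[(2R,3R,5S,6S)-3-[2-(benzyloxy)ethyl]-5-(hydroxymethyl)-6-methoxyoxan-2-yl]phenyl pivalate | CO[C@H]1O[C@@H](c2ccc(OC(=O)C(C)(C)C)cc2)[C@@H](CCOCc2ccccc2)C[C@H]1CO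
F7 | step 13 | 4-[(2R,3S,5R)-5-{[(tert-butyldimethylsilyl)oxy]methyl}-3-(prop-2-en-1-yl)oxan-2-yl]phenyl pivalate | C=CC[C@H]2C[C@@H](CO[Si](C)(C)C(C)(C)C)CO[C@H]2c2ccc(OC(=O)C(C)(C)C)cc2
F8 | step 18 | butyl{4-[(tert-butyldimethylsilyl)oxy]phenyl}zinc | CCCC[Zn]c1ccc(O[Si](C)(C)C(C)(C)C)cc1
A1 | alternative 1 | 1,5-bis[(4R)-4-benzyl-2-oxo-1,3-oxazolidin-3-yl]pentane-1,5-dione | O=C(CCCC(=O)N1[C@H](Cc2ccccc2)COC1=O)N1[C@H](Cc2ccccc2)COC1=O
A2 | alternative 1 | twofold-symmetric bis-anti-aldol adduct, 2,4-bis(hydroxy{4-[(tert-butyldimethylsilyl)oxy]phenyl}methyl)pentanedioyl bis[(4R)-4-benzyloxazolidin-2-one] | O=C(N1[C@H](Cc2ccccc2)COC1=O)[C@H]([C@@H](O)c1ccc(O[Si](C)(C)C(C)(C)C)cc1)C[C@@H]([C@@H](O)c1ccc(O[Si](C)(C)C(C)(C)C)cc1)C(=O)N1[C@H](Cc2ccccc2)COC1=O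
A3 | alternative 1 | 4-[(tert-butyldimethylsilyl)oxy]benzaldehyde | O=Cc1ccc(O[Si](C)(C)C(C)(C)C)cc1
A4 | alternative 2 | methoxymethyl ether of {4-[(tert-butyldimethylsilyl)oxy]phenyl}(4-{4-[(tert-butyldimethylsilyl)oxy]phenyl}cyclohex-3-en-1-yl)methanol | COCO[C@@H](c1ccc(O[Si](C)(C)C(C)(C)C)cc1)[C@@H]1CC=C(c2ccc(O[Si](C)(C)C(C)(C)C)cc2)CC1
A5 | alternative 2 | 2,6-bis{4-[(tert-butyldimethylsilyl)oxy]phenyl}-3-oxabicyclo[3.3.1]non-6-ene | C1C=C(c3ccc(O[Si](C)(C)C(C)(C)C)cc3)[C@@H]2C[C@H]1[C@H](c1ccc(O[Si](C)(C)C(C)(C)C)cc1)OC2
A6 | alternative 3 | methyl 5-[(S)-hydroxy{4-[(tert-butyldimethylsilyl)oxy]phenyl}methyl]furan-3-carboxylate | O[C@H](c1cc(C(=O)OC)co1)c1ccc(O[Si](C)(C)C(C)(C)C)cc1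
A7 | alternative 3 | methyl 6-{4-[(tert-butyldimethylsilyl)oxy]phenyl}-2-hydroxy-5-oxo-5,6-dihydro-2H-pyran-3-carboxylate (C6 anomers, target numbering) | O=C1C=C(C(=O)OC)C(O)O[C@H]1c1ccc(O[Si](C)(C)C(C)(C)C)cc1
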